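The numbers in the tables were computed for an exercise; scatter was added.

In a one-step world with a catalyst that never tires, L = ln(σ/(σ − P)), where σ is the substrate charge and P the target, climbs in a straight line, and its slope s is a pseudo-first-order constant. So a bend in that slope says that more than the one step is at work, and in the runs below I shall read the bend as wear on the catalyst, which is my assumption.

| flask | substrate | coupling partner | free catalyst | target | time |
|---|---|---|---|---|---|
| east | 0.200 M | 0.500 M | 0.00100 M |  |  |
| south-west | 0.0800 M | 0.380 M | 0.00100 M |  |  |
| north-west | 0.200 M | 0.500 M | 0.00300 M |  |  |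
| north | 0.200 M | 0.500 M | 0.00100 M | 0.0600 M |  |
| west | 0.0660 M | 1.00 M | 0.00100 M |  | 71 min |

| run | time / min | [target] / M |
|---|---|---|
| east run | 3.2 | 0.0126 |
| east run | 9.6 | 0.0329 |
| east run | 18 | 0.0541 |
| east run | 29 | 0.0766 |
| east run | 41 | 0.0882 |
| east run | 55 | 0.1000 |
| east run | 71 | 0.1073 |
| south-west run | 3.2 | 0.0056 |
| south-west run | 9.6 | 0.0133 |
| south-west run | 18 | 0.0225 |
| south-west run | 29 | 0.0333 |
| south-west run | 41 | 0.0387 |
| south-west run | 55 | 0.0429 |
| south-west run | 71 | 0.0445 |
| north-west run | 3.2 | 0.0359 |
| north-west run | 9.6 | 0.0861 |
| north-west run | 18 | 0.1250 |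
| north-west run | 29 | 0.1492 |
| north-west run | 41 | 0.1581 |
| north-west run | 55 | 0.1608 |
| north-west run | 71 | 0.1583 |
| north run | 3.2 | 0.0713 |
| north run | 9.6 | 0.0933 |
| north run | 18 | 0.1117 |
| north run | 29 | 0.1298 |
| north run | 41 | 0.1409 |
| north run | 55 | 0.1520 |
| north run | 71 | 0.1536 |

(standard deviation of a reading: 0.001 M)

- Overall: substrate + coupling partner -> target, with free catalyst as catalyst.
- Constant volume, constant temperature.
- Bound and free are read together.
- An order is taken over about fifteen percent of the charge, up and down.

- order of the initial rate in [free catalyst], near the charge of the east run, the rate being that where two percent of its substrate are target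
- target in the west run at 71 min, as a share of the substrate charged

Read the east table from top to bottom. Up to 9.6 min the slope is 0.0187 min⁻¹, but between 41 min and 71 min it is 0.00624 min⁻¹. Spread over the time between those two windows, that is a decay rate λ of 0.0214 min⁻¹. Taken back to time zero, the east slope starts at 0.0208 min⁻¹.

Now read the north-west table, which has 3.00 times the catalyst. Its first slope is 0.0618 min⁻¹, against 0.0203 min⁻¹ in the east run, which gives an order in catalyst of 1.01. Its slope then bends at 0.0178 min⁻¹, well below 0.0642 min⁻¹, so the decay does not scale with turnover.

My bet is that coupling partner wears the catalyst out, though I have not separated that from wear on a plain clock, and the north-west readings, 0.1608 M at 55 min and 0.1583 M at 71 min, hint at a loss of target that the bend may hold as well. The east run had 0.423 M of partner at mid-window, so I define κ, the wear coefficient, as λ per unit of partner 0.0506 L mol⁻¹ min⁻¹.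

The south-west run starts on a slope of 0.0189 min⁻¹, close to the east run's, so I keep the starting slope for the west run too. That is an assumption, since the south-west run keeps the same excess of partner, 0.300 M.

In the west run, 1.00 M of partner gives a wear of 0.0506 min⁻¹, and L at 71 min comes to 0.398. I therefore commit to order 1 and 32.9%.

The forecast gives order 1 and 65%, more than my figure: “I expect about 65%, with wide uncertainty.”

The flask gives order 1.0 and 40.7%, which is 7.8 percentage points above my figure.

    free catalyst + substrate ⇌ catalyst-substrate complex (23.82 L mol⁻¹ min⁻¹, 0.7320 min⁻¹)
    catalyst-substrate complex + coupling partner → target + free catalyst (80.40 L mol⁻¹ min⁻¹)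
    free catalyst + coupling partner → spent catalyst + coupling partner (0.03156 L mol⁻¹ min⁻¹)
    target → decomposed product (0.003726 min⁻¹)

In the west run, target came from the catalyst-substrate complex and coupling partner, while free catalyst, in 1.00 M of partner at the start, turned into spent catalyst with a lifetime of 31.7 min at that charge, and target went over to decomposed product at 0.00373 min⁻¹. The north-west run, with 0.00300 M of free catalyst and 0.414 M of partner at 9.6 min, comes on κ to 0.121 M of target at 18 min, and it read 0.1250 M.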